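**Plan**

Numbering: chroman O1–C8a (arene = ring A, dihydropyran = ring B); the side chain runs from C1′ (on C2) to C9′ (CO2H).
Cuts, last-made bond first: C7′=C8′ (Z-olefination), C5′–C6′ (allylic alkylation), C5′–H (allylic oxidation), O1–C8a (aryl ether, closes ring B), C4–C4a (sp3–sp2 cross-coupling).
Enabling feature: C2 of ring B bears O1, a methyl group, the C3–C4 bridge to ring A and a 4-methylpent-3-enyl arm. These are the four groups on the carbinol carbon of (R)-linalool if its vinyl group is read as C3–C4, so ring B lacks only the O1–C8a bond.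
Forward: ring A is bought as an aniline and given iodine at the future C4a and bromine at the future C8a. Hydroborated linalool is joined at C4a, ring B closes at O1–C8a, and the chain is then grown outward from C5′ to C9′.
Stereochemistry: C2 (R) comes unchanged from (R)-(−)-linalool, because none of its four bonds is ever broken. C3′=C4′ (E) comes from the SeO2 ene/[2,3]-shift sequence, and C7′=C8′ (Z) from the Still–Gennari olefination.

Key step: step 4

Assumption: (R)-(−)-linalool is bought in the highest enantiomeric grade on offer; since no bond at its carbinol carbon is broken, the enantiomeric purity of the target equals that of the purchased lot.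

**Step 1**
Reactants: 1 4-methoxy-2-methylaniline
Product: 2 2-iodo-4-methoxy-6-methylaniline
Conditions: BnMe3N·ICl2 (1.05 equiv), CaCO3, CH2Cl2/MeOH, rt, dark
Reagents that add atoms: benzyltrimethylammonium dichloroiodate, C[N+](C)(C)Cc1ccccc1.Cl[I-]Cl
Why: Electrophilic aromatic iodination in which the free amino group is the strongest donor, its para position is blocked by methoxy and one ortho position by methyl, so iodine should enter at the remaining ortho carbon (future C4a) while CaCO3 keeps the amine unprotonated.

**Step 2**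
Reactants: 2 2-iodo-4-methoxy-6-methylaniline
Product: 4 2-bromo-1-iodo-5-methoxy-3-methylbenzene, via diazonium bromide 3 (not isolated)
Conditions: NaNO2, 48% aq. HBr, 0 °C; then CuBr (30 mol %), aq. HBr, 0 → 50 °C
Reagents that add atoms: hydrogen bromide, Br; sodium nitrite, [Na+].[O-]N=O (its nitrogen is carried only by 3)
Why: Sandmeyer reaction, in which diazotisation and copper-mediated bromine transfer to the aryl radical replace nitrogen by bromine at the carbon that becomes C8a, while the aryl iodide and the methyl ether tolerate aqueous HBr at this temperature.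

**Step 3**
Reactants: 4 2-bromo-1-iodo-5-methoxy-3-methylbenzene; 5 (R)-(−)-linalool
Product: 7 (3R)-1-(2-bromo-5-methoxy-3-methylphenyl)-3,7-dimethyloct-6-en-3-ol, via B-alkyl-9-BBN borane 6 (not isolated)
Conditions: 5, 9-BBN (1.5 equiv), THF, 0 °C → rt; then 4, PdCl2(dppf) (5 mol %), Cs2CO3, DMF/H2O, rt → 45 °C
Reagents that add atoms: 9-borabicyclo[3.3.1]nonane, B1C2CCCC1CCC2 (its boron frame is carried only by 6; the product keeps one hydrogen)
Why: Anti-Markovnikov hydroboration with bulky 9-BBN selects the monosubstituted vinyl group over the trisubstituted alkene, and the B-alkyl Suzuki–Miyaura coupling occurs at the carbon–iodine bond, which adds to zerovalent palladium far faster than the carbon–bromine bond; the carbinol carbon takes no part and keeps its configuration.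

**Step 4**
Reactants: 7 (3R)-1-(2-bromo-5-methoxy-3-methylphenyl)-3,7-dimethyloct-6-en-3-ol
Product: 8 (2R)-6-methoxy-2,8-dimethyl-2-(4-methylpent-3-en-1-yl)-3,4-dihydro-2H-chromene
Conditions: Pd(OAc)2 (5 mol %), 2-(di-tert-butylphosphino)-1,1′-binaphthyl (7 mol %), Cs2CO3 (1.5 equiv), toluene, 80 °C
Reagents that add atoms: none
Why: Zerovalent palladium, formed in situ from Pd(OAc)2 and the phosphine, inserts into the C8a–Br bond, carbonate-assisted exchange of bromide for the tertiary alkoxide gives a seven-membered oxapalladacycle (Pd, C8a, C4a, C4, C3, C2, O1), and carbon–oxygen reductive elimination from divalent palladium releases the ether. The closest known reaction type is the intramolecular Buchwald–Hartwig-type etherification of aryl bromides by pendant alcohols, which is established for tertiary alcohols that give 2,2-dialkylchromans. Ring B closes by contraction of the seven-membered metallacycle to the six-membered ring, with O1 bonding to the ipso carbon C8a inside the coordination sphere of the metal. No stereocentre is created, and C2 stays R because oxygen, not carbon, is the reacting atom and the C2–O1 bond is never broken. The selectivity needed is ether formation ahead of hydrodebromination: C2 is fully substituted, so the palladium alkoxide offers no β-hydrogen, and the bulky electron-rich ligand drives reductive elimination at the doubly ortho-flanked, methoxy-rich aryl group. A Heck reaction with the trisubstituted alkene would need an eight-membered ring, so that alkene should stay a spectator.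

**Step 5**
Reactants: 8 (2R)-6-methoxy-2,8-dimethyl-2-(4-methylpent-3-en-1-yl)-3,4-dihydro-2H-chromene
Product: 10 (2E)-5-[(2R)-6-methoxy-2,8-dimethyl-3,4-dihydro-2H-chromen-2-yl]-2-methylpent-2-en-1-ol, via E-enal 9 (not isolated)
Conditions: SeO2 (0.3 equiv), t-BuOOH (2.5 equiv), CH2Cl2, 0 °C → rt; then crude, NaBH4, MeOH, 0 °C
Reagents that add atoms: tert-butyl hydroperoxide, CC(C)(C)OO
Why: Riley allylic oxidation in its catalytic SeO2/t-BuOOH form, where the ene reaction at the more substituted alkene terminus and the [2,3]-sigmatropic shift of the allylseleninic acid place oxygen on the methyl group trans to the chain and thereby fix C3′=C4′ as E, and NaBH4 returns over-oxidised enal 9 to the alcohol by 1,2-reduction.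

**Step 6**
Reactants: 10 (2E)-5-[(2R)-6-methoxy-2,8-dimethyl-3,4-dihydro-2H-chromen-2-yl]-2-methylpent-2-en-1-ol
Product: 11 (2R)-2-[(3E)-5-bromo-4-methylpent-3-en-1-yl]-6-methoxy-2,8-dimethyl-3,4-dihydro-2H-chromene
Conditions: CBr4, PPh3, CH2Cl2, 0 °C; used without storage
Reagents that add atoms: tetrabromomethane, BrC(Br)(Br)Br
Why: Appel reaction, in which SN2 displacement of the oxyphosphonium group at the primary allylic carbon under neutral conditions should give the bromide without allylic transposition or loss of alkene geometry.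

**Step 7**
Reactants: 11 (2R)-2-[(3E)-5-bromo-4-methylpent-3-en-1-yl]-6-methoxy-2,8-dimethyl-3,4-dihydro-2H-chromene
Product: 12 (4E)-7-[(2R)-6-methoxy-2,8-dimethyl-3,4-dihydro-2H-chromen-2-yl]-4-methylhept-4-enenitrile
Conditions: MeCN (5 equiv), n-BuLi (4.5 equiv), THF, −78 °C; then 11, −78 → −40 °C
Reagents that add atoms: acetonitrile, CC#N
Why: SN2 alkylation of a metallated nitrile by a primary allylic bromide, a standard two-carbon homologation of prenyl-type bromides, with the excess of carbanion and the low temperature holding back a second alkylation.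

**Step 8**
Reactants: 12 (4E)-7-[(2R)-6-methoxy-2,8-dimethyl-3,4-dihydro-2H-chromen-2-yl]-4-methylhept-4-enenitrile
Product: 14 (4E)-7-[(2R)-6-methoxy-2,8-dimethyl-3,4-dihydro-2H-chromen-2-yl]-4-methylhept-4-enal, via N-diisobutylaluminio imine 13 (not isolated)
Conditions: i-Bu2AlH (1.3 equiv), toluene, −78 °C; then 1 M aq. HCl, 0 °C, brief
Reagents that add atoms: water, O; diisobutylaluminium hydride, CC(C)C[AlH]CC(C)C (its aluminium is carried only by 13)
Why: Partial reduction of a nitrile with i-Bu2AlH, where a single hydride addition gives the N-aluminated imine 13, which resists further reduction in the cold and is hydrolysed to the aldehyde on acidic work-up, so the alcohol oxidation level cannot be reached.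

**Step 9**
Reactants: 14 (4E)-7-[(2R)-6-methoxy-2,8-dimethyl-3,4-dihydro-2H-chromen-2-yl]-4-methylhept-4-enal; 15 ethyl 2-[bis(2,2,2-trifluoroethoxy)phosphoryl]propanoate
Product: 17 ethyl (2Z,6E)-9-[(2R)-6-methoxy-2,8-dimethyl-3,4-dihydro-2H-chromen-2-yl]-2,6-dimethylnona-2,6-dienoate, via potassium phosphonate carbanion 16 (not isolated)
Conditions: 15, KN(SiMe3)2, 18-crown-6, THF, −78 °C; then 14, −78 °C
Reagents that add atoms: potassium bis(trimethylsilyl)amide, C[Si](C)(C)[N-][Si](C)(C)C.[K+] (its potassium is carried only by 16)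
Why: Still–Gennari variant of the Horner–Wadsworth–Emmons olefination, in which the electron-poor bis(trifluoroethyl) phosphonate and the crown-sequestered potassium ion make the kinetic adduct collapse faster than it reverts, so the Z-trisubstituted enoate (chain and ester cis) should prevail with this unbranched aliphatic aldehyde.

**Step 10**
Reactants: 17 ethyl (2Z,6E)-9-[(2R)-6-methoxy-2,8-dimethyl-3,4-dihydro-2H-chromen-2-yl]-2,6-dimethylnona-2,6-dienoate
Product: 19 (2Z,6E)-9-[(2R)-6-methoxy-2,8-dimethyl-3,4-dihydro-2H-chromen-2-yl]-2,6-dimethylnona-2,6-dienoic acid, via lithium carboxylate 18 (not isolated)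
Conditions: LiOH, THF/EtOH/H2O, 45 °C; then 1 M aq. HCl to pH 3, 0 °C
Reagents that add atoms: lithium hydroxide, [Li+].[OH-]
Why: Ester saponification by acyl–oxygen cleavage followed by acidification, with hydroxide too weak a base to remove a γ-proton, so the Z geometry of the α-methyl enoate, the E alkene and the remote C2 centre should all be retained.

**Compound list**

1 | 4-methoxy-2-methylaniline | COc1ccc(N)c(C)c1 | starting material
2 | 2-iodo-4-methoxy-6-methylaniline | COc1cc(C)c(N)c(I)c1 | intermediate
3 | 2-iodo-4-methoxy-6-methylbenzenediazonium bromide | COc1cc(C)c([N+]#N)c(I)c1.[Br-] | intermediate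
4 | 2-bromo-1-iodo-5-methoxy-3-methylbenzene | COc1cc(C)c(Br)c(I)c1 | intermediate
5 | (R)-(−)-linalool = (3R)-3,7-dimethylocta-1,6-dien-3-ol | C=C[C@@](C)(CCC=C(C)C)O | starting material
6 | (3S)-1-(9-borabicyclo[3.3.1]nonan-9-yl)-3,7-dimethyloct-6-en-3-ol (same spatial arrangement as 5; the descriptor changes because boron ranks below carbon) | B1(C2CCCC1CCC2)CC[C@@](C)(CCC=C(C)C)O | intermediate
7 | (3R)-1-(2-bromo-5-methoxy-3-methylphenyl)-3,7-dimethyloct-6-en-3-ol | COc1cc(C)c(Br)c(c1)CC[C@@](C)(CCC=C(C)C)O | intermediate
8 | (2R)-6-methoxy-2,8-dimethyl-2-(4-methylpent-3-en-1-yl)-3,4-dihydro-2H-chromene | COc1cc(C)c2c(c1)CC[C@@](C)(CCC=C(C)C)O2 | intermediate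
9 | (2E)-5-[(2R)-6-methoxy-2,8-dimethyl-3,4-dihydro-2H-chromen-2-yl]-2-methylpent-2-enal | COc1cc(C)c2c(c1)CC[C@@](C)(CC/C=C(\C)C=O)O2 | intermediate
10 | (2E)-5-[(2R)-6-methoxy-2,8-dimethyl-3,4-dihydro-2H-chromen-2-yl]-2-methylpent-2-en-1-ol | COc1cc(C)c2c(c1)CC[C@@](C)(CC/C=C(\C)CO)O2 | intermediate
11 | (2R)-2-[(3E)-5-bromo-4-methylpent-3-en-1-yl]-6-methoxy-2,8-dimethyl-3,4-dihydro-2H-chromene | COc1cc(C)c2c(c1)CC[C@@](C)(CC/C=C(\C)CBr)O2 | intermediate
12 | (4E)-7-[(2R)-6-methoxy-2,8-dimethyl-3,4-dihydro-2H-chromen-2-yl]-4-methylhept-4-enenitrile | COc1cc(C)c2c(c1)CC[C@@](C)(CC/C=C(\C)CCC#N)O2 | intermediate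
13 | N-(diisobutylaluminio) imine of aldehyde 14 | COc1cc(C)c2c(c1)CC[C@@](C)(CC/C=C(\C)CCC=N[Al](CC(C)C)CC(C)C)O2 | intermediate
14 | (4E)-7-[(2R)-6-methoxy-2,8-dimethyl-3,4-dihydro-2H-chromen-2-yl]-4-methylhept-4-enal | COc1cc(C)c2c(c1)CC[C@@](C)(CC/C=C(\C)CCC=O)O2 | intermediate
15 | ethyl 2-[bis(2,2,2-trifluoroethoxy)phosphoryl]propanoate (racemic at the α-carbon, which becomes sp2) | CCOC(=O)C(C)P(=O)(OCC(F)(F)F)OCC(F)(F)F | starting material
16 | potassium salt of the α-carbanion of 15 | CCOC(=O)[C-](C)P(=O)(OCC(F)(F)F)OCC(F)(F)F.[K+] | intermediate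
17 | ethyl (2Z,6E)-9-[(2R)-6-methoxy-2,8-dimethyl-3,4-dihydro-2H-chromen-2-yl]-2,6-dimethylnona-2,6-dienoate | COc1cc(C)c2c(c1)CC[C@@](C)(CC/C=C(\C)CC/C=C(/C)C(=O)OCC)O2 | intermediate
18 | lithium (2Z,6E)-9-[(2R)-6-methoxy-2,8-dimethyl-3,4-dihydro-2H-chromen-2-yl]-2,6-dimethylnona-2,6-dienoate | COc1cc(C)c2c(c1)CC[C@@](C)(CC/C=C(\C)CC/C=C(/C)C(=O)[O-])O2.[Li+] | intermediate
19 | (2Z,6E)-9-[(2R)-6-methoxy-2,8-dimethyl-3,4-dihydro-2H-chromen-2-yl]-2,6-dimethylnona-2,6-dienoic acid | COc1cc(C)c2c(c1)CC[C@@](C)(CC/C=C(\C)CC/C=C(/C)C(=O)O)O2 | target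

**Step count**

Total steps: 10. The longest linear sequence is 10 steps (1 → 19); 5 enters at step 3 and 15 at step 9.

**Steps most likely to fail**

Step 4. Oxidative addition into the electron-rich carbon–bromine bond, hemmed in by two ortho groups, may be sluggish, and hydrodebromination may then take over.
- The fallback changes both the halide and the metal while forming the same O1–C8a bond.
- It sets out from 7. Deprotonation and bromine–lithium exchange (t-BuLi, 3.2 equiv, THF, −78 °C) would give lithium (3R)-1-(2-lithio-5-methoxy-3-methylphenyl)-3,7-dimethyloct-6-en-3-olate F1.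
- An I2 quench and aqueous work-up would then give (3R)-1-(2-iodo-5-methoxy-3-methylphenyl)-3,7-dimethyloct-6-en-3-ol F2.
- The weaker carbon–halogen bond of F2 permits an intramolecular Ullmann-type etherification (CuI, 1,10-phenanthroline, Cs2CO3, toluene, 110 °C). This rejoins the route at 8.

Step 5. The risks are incomplete conversion, over-oxidation, and attack at the other allylic position.
- The fallback replaces C–H oxidation by cleavage and rebuilding of the alkene, setting out from 8.
- Lemieux–Johnson cleavage (OsO4 cat., NaIO4, 2,6-lutidine, dioxane/H2O) would give 3-[(2S)-6-methoxy-2,8-dimethyl-3,4-dihydro-2H-chromen-2-yl]propanal F3. C2 keeps the same spatial arrangement; the descriptor changes because the chain gains rank.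
- An E-selective Wittig reaction with the stabilised ylide Ph3P=C(CH3)CO2Et (toluene, 80 °C) would give ethyl (2E)-5-[(2R)-6-methoxy-2,8-dimethyl-3,4-dihydro-2H-chromen-2-yl]-2-methylpent-2-enoate F4.
- i-Bu2AlH (2.2 equiv, CH2Cl2, −78 °C) would reduce F4 to the allylic alcohol, rejoining the route at 10.

Step 3. The free hydroxyl may consume the borane, the alkylborane may undergo protodeboronation, and halide selectivity may erode.
- The fallback makes the C4–C4a bond without boron, setting out from 4 and 5.
- A Mizoroki–Heck arylation of the vinyl group (Pd(OAc)2, n-Bu4NCl, NaHCO3, DMF, 50 °C) can eliminate only toward the benzylic hydrogen, because the neighbouring carbinol carbon has none. It would give (1E,3R)-1-(2-bromo-5-methoxy-3-methylphenyl)-3,7-dimethylocta-1,6-dien-3-ol F5.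
- Diimide (2-nitrobenzenesulfonohydrazide, Et3N, CH2Cl2, rt) should saturate the disubstituted styrene bond ahead of the trisubstituted alkene and leave the carbon–bromine bond untouched. This rejoins the route at 7.

**Further compounds**

F1 | step 4 | lithium (3R)-1-(2-lithio-5-methoxy-3-methylphenyl)-3,7-dimethyloct-6-en-3-olate | COc1cc(C)c([Li])c(c1)CC[C@@](C)(CCC=C(C)C)O[Li]
F2 | step 4 | (3R)-1-(2-iodo-5-methoxy-3-methylphenyl)-3,7-dimethyloct-6-en-3-ol | COc1cc(C)c(I)c(c1)CC[C@@](C)(CCC=C(C)C)O
F3 | step 5 | 3-[(2S)-6-methoxy-2,8-dimethyl-3,4-dihydro-2H-chromen-2-yl]propanal | COc1cc(C)c2c(c1)CC[C@@](C)(CCC=O)O2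
F4 | step 5 | ethyl (2E)-5-[(2R)-6-methoxy-2,8-dimethyl-3,4-dihydro-2H-chromen-2-yl]-2-methylpent-2-enoate | COc1cc(C)c2c(c1)CC[C@@](C)(CC/C=C(\C)C(=O)OCC)O2
F5 | step 3 | (1E,3R)-1-(2-bromo-5-methoxy-3-methylphenyl)-3,7-dimethylocta-1,6-dien-3-ol | COc1cc(C)c(Br)c(c1)/C=C/[C@@](C)(CCC=C(C)C)O
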